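**Retrosynthetic overview**
1. The strategy rests on the hexasubstituted benzene ring, in which three oxygen-bearing carbons (C–OH, C–OH, C–OMe) alternate with three carbon-substituted carbons (aroyl, methylbutenyl, CH2 side chain). It divides into three two-carbon C–C(O) pieces, and the chain ArCH2–CH(isopropenyl)–CH2CH2–C(Me)=CH2 is ring-opened (R)-limonene.
2. Last C–C bond: the ring carbon between the two hydroxyls to the ketone carbon, made by ortho-lithiation of a bis-MOM ether at its only ring C–H, addition to 3-(methoxymethoxy)benzaldehyde, oxidation and MOM removal.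
3. Central ring: benzannulation of a 2-alkyl-3-siloxycyclobutenone with (E)-1-methoxy-5-methylhex-3-en-1-yne. The cyclobutenone comes from ketene and a siloxyalkyne, itself made by Kowalski homologation of the limonene-derived ester, so that limonene C2 ends as the ring C–OH carbon next to the side chain and the CH2Br2 carbon as the ring carbon carrying the benzylic CH2.
4. Enynyl ether: Negishi coupling of methoxyethynylzinc chloride with (E)-1-iodo-3-methylbut-1-ene from hydrozirconation of 3-methylbut-1-yne.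
5. Ring order: the four-membered cyclobutenone first, then the central benzene ring, and the bought 3-oxygenated phenyl ring attached last.

Key step: step 10

**Remarks on the chemistry**
- R* stands for the (2R)-5-methyl-2-(prop-1-en-2-yl)hex-5-en-1-yl group, whose stereocentre is C4 of (R)-limonene; the isopropenyl, ring-side CH2 and chain-side CH2 branches keep their CIP order throughout, so (R)-limonene gives the (R)-target.
- Ketene for step 7 is taken as the gas from pyrolysis of acetone, because amine dehydrohalogenation of an acetyl halide delivers the parent ketene poorly and its acylammonium salt would attack the silyl ynol ether.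
- Epoxide 2 is a mixture of the two epoxide diastereomers and benzhydrol 31 a mixture of carbinol epimers; each mixture converges in the next step, and the SMILES leave these centres open.

**Route**

Step 1
Reactants: 1 (R)-(+)-limonene
Product: 2 (4R)-limonene 1,2-epoxide
Conditions: mCPBA (1.0 equiv), NaHCO3, CH2Cl2, 0 °C
Reagents that add atoms: mCPBA, O=C(OO)c1cccc(Cl)c1
Why: Prilezhaev epoxidation, in which the trisubstituted ring alkene is more electron-rich than the 1,1-disubstituted isopropenyl alkene and should react first with one equivalent of peracid, leaving C4 untouched.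

Step 2
Reactants: 2 (4R)-limonene 1,2-epoxide
Product: 4 (3R)-6-oxo-3-(prop-1-en-2-yl)heptanal, via diol 3 (not isolated)
Conditions: H5IO6, THF/H2O, 0 °C → rt
Reagents that add atoms: water, O
Why: Aqueous periodic acid should open the epoxide to the trans-diol and cleave it in the same flask (Malaprade glycol cleavage), giving the methyl ketone from C1 and the aldehyde from C2 while the stereocentre, which is β to the aldehyde, is not affected.

Step 3
Reactants: 4 (3R)-6-oxo-3-(prop-1-en-2-yl)heptanal
Product: 5 (3R)-6-oxo-3-(prop-1-en-2-yl)heptanoic acid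
Conditions: NaClO2, NaH2PO4, 2-methylbut-2-ene, t-BuOH/H2O, 0 °C → rt
Reagents that add atoms: sodium chlorite, [Na+].[O-]Cl=O
Why: Pinnick oxidation converts only the aldehyde, and the sacrificial alkene should intercept HOCl before it can attack the isopropenyl group.

Step 4
Reactants: 5 (3R)-6-oxo-3-(prop-1-en-2-yl)heptanoic acid
Product: 6 methyl (3R)-6-oxo-3-(prop-1-en-2-yl)heptanoate
Conditions: MeI, K2CO3, DMF, rt
Reagents that add atoms: iodomethane, CI
Why: SN2 O-alkylation of the carboxylate, under a base too weak to alkylate the ketone enolate.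

Step 5
Reactants: 6 methyl (3R)-6-oxo-3-(prop-1-en-2-yl)heptanoate
Product: 7 methyl (3R)-6-methyl-3-(prop-1-en-2-yl)hept-6-enoate
Conditions: Ph3PCH3Br, KOt-Bu, THF, 0 °C → rt
Reagents that add atoms: methyltriphenylphosphonium bromide, C[P+](c1ccccc1)(c1ccccc1)c1ccccc1.[Br-]
Why: Wittig methylenation, in which the unstabilised ylide adds to the ketone and leaves the methyl ester alone.

Step 6
Reactants: 7 methyl (3R)-6-methyl-3-(prop-1-en-2-yl)hept-6-enoate
Product: 10 triisopropyl{[(4R)-7-methyl-4-(prop-1-en-2-yl)oct-7-en-1-yn-1-yl]oxy}silane, via dibromo enolate 8 (not isolated), via lithium ynolate 9 (not isolated)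
Conditions: CH2Br2, LiTMP (lithium 2,2,6,6-tetramethylpiperidide), THF, −78 °C; add 7; n-BuLi, −78 °C → rt; then i-Pr3SiCl, −78 °C → rt
Reagents that add atoms: dibromomethane, BrCBr; triisopropylsilyl chloride, CC(C)[Si](Cl)(C(C)C)C(C)C
Why: Kowalski ester homologation stopped at the ynolate, in which LiCHBr2 adds to the ester, bromine–lithium exchange on the dibromo enolate triggers a 1,2-shift of the alkyl group onto the carbenoid carbon, and the bulky silyl chloride should silylate the ynolate on oxygen.

Step 7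
Reactants: 10 triisopropyl{[(4R)-7-methyl-4-(prop-1-en-2-yl)oct-7-en-1-yn-1-yl]oxy}silane; 11 acetone
Product: 13 2-R*-3-[(triisopropylsilyl)oxy]cyclobut-2-en-1-one, via ketene 12 (not isolated)
Conditions: ketene gas (11 over a glowing Ni–Cr filament, ca. 700 °C) passed into 10, CH2Cl2, 0 °C → rt
Reagents that add atoms: none
Why: Polar [2+2] cycloaddition of ketene with the electron-rich siloxyalkyne, in which the alkyl-bearing alkyne carbon attacks the ketene carbonyl carbon and the siloxy-bearing carbon closes onto the ketene CH2, so the four-membered ring forms as the 2-alkyl-3-siloxy regioisomer.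

Step 8
Reactants: 14 3-methylbut-1-yne
Product: 16 (E)-1-iodo-3-methylbut-1-ene, via alkenylzirconocene 15 (not isolated)
Conditions: Cp2Zr(H)Cl, CH2Cl2, rt; then I2, 0 °C
Reagents that add atoms: iodine, II
Why: Hydrozirconation adds Zr–H syn with zirconium on the terminal carbon, and iodinolysis of the C–Zr bond with retention should give the E-iodide.

Step 9
Reactants: 16 (E)-1-iodo-3-methylbut-1-ene; 17 2-chloro-1,1-dimethoxyethane
Product: 20 (3E)-1-methoxy-5-methylhex-3-en-1-yne, via lithium methoxyacetylide 18 (not isolated), via methoxyethynylzinc chloride 19 (not isolated)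
Conditions: 17, LiNEt2 (3 equiv, from Et2NH/n-BuLi), THF, 0 °C; ZnCl2, 0 °C; then 16, Pd(PPh3)4 (cat.), rt
Reagents that add atoms: none
Why: Double elimination (methanol, then HCl) and deprotonation give the lithium acetylide, and after transmetalation to zinc a Negishi sp–sp2 coupling with the alkenyl iodide should proceed with retention of the E geometry.

Step 10
Reactants: 13 2-R*-3-[(triisopropylsilyl)oxy]cyclobut-2-en-1-one; 20 (3E)-1-methoxy-5-methylhex-3-en-1-yne
Product: 25 3-methoxy-4-R*-2-[(1E)-3-methylbut-1-en-1-yl]-5-[(triisopropylsilyl)oxy]phenol, via vinylketene 21 (not isolated), via alkenylcyclobutenone 22 (not isolated), via dienylketene 23 (not isolated), via cyclohexadienone 24 (not isolated)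
Conditions: PhMe, 20 (2 equiv), 110 °C, sealed tube
Reagents that add atoms: none
Why: Heating opens 13 by 4π electrocyclic cleavage of its C1–C4 bond to the siloxy vinylketene 21, whose ketene C=C adds the ynol ether in a polar [2+2] to give 22; a second 4π opening between the carbonyl carbon and the quaternary carbon gives dienylketene 23, which closes the six-membered carbocycle by thermal 6π electrocyclisation (ketene carbon to terminal CH2), and dienone 24 then tautomerises irreversibly to the phenol. This is the Danheiser benzannulation of a cyclobutenone-derived vinylketene with an alkoxyalkyne, here run with a 3-siloxycyclobutenone of the known ketene–siloxyalkyne adduct type. The net change is insertion of the two alkyne carbons between C1 and C2 of the cyclobutenone, which creates the ring bonds C(OH)–C(methylbutenyl) and C(OMe)–C(CH2 of R*) and delivers the three ring oxygens already differentiated as OH, OMe and OTIPS. No stereocentre is created: the transient quaternary centre of 22 is lost on ring opening, the R* centre is remote from every reacting atom, and the E-alkene is a spectator. Regiochemistry requires the alkyne carbon β to the methoxy group, the one carrying the methylbutenyl group, to bond to the ketene carbonyl carbon, which the oxygen polarisation of the ynol ether should enforce; chemoselectivity requires the ynol ether to outpace the two unactivated 1,1-disubstituted alkenes, which its much higher nucleophilicity and its use in excess should secure. Because a methyl ether cannot fragment by retro-ene loss of an alkene, the ynol ether should persist at the temperature needed to open the donor-stabilised cyclobutenone, and 23 contains only one hexatriene able to close.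

Step 11
Reactants: 25 3-methoxy-4-R*-2-[(1E)-3-methylbut-1-en-1-yl]-5-[(triisopropylsilyl)oxy]phenol
Product: 26 5-methoxy-4-R*-6-[(1E)-3-methylbut-1-en-1-yl]benzene-1,3-diol
Conditions: n-Bu4NF, THF, 0 °C
Reagents that add atoms: none
Why: Fluoride-driven cleavage of the aryl silyl ether, fast because phenoxide is a good leaving group from silicon, with alkenes and the methyl ether inert.

Step 12
Reactants: 26 5-methoxy-4-R*-6-[(1E)-3-methylbut-1-en-1-yl]benzene-1,3-diol
Product: 27 3-methoxy-1,5-bis(methoxymethoxy)-4-R*-2-[(1E)-3-methylbut-1-en-1-yl]benzene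
Conditions: MOMCl, i-Pr2NEt, CH2Cl2, 0 °C → rt
Reagents that add atoms: chloromethyl methyl ether, COCCl
Why: O-alkylation of both phenols with the α-chloro ether (Williamson-type acetal formation) installs two groups that later direct the metalation.

Step 13
Reactants: 28 3-hydroxybenzaldehyde
Product: 29 3-(methoxymethoxy)benzaldehyde
Conditions: MOMCl, i-Pr2NEt, CH2Cl2, 0 °C → rt
Reagents that add atoms: chloromethyl methyl ether, COCCl
Why: The same phenol O-alkylation masks the acidic OH so that the aldehyde can accept an aryllithium.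

Step 14
Reactants: 27 3-methoxy-1,5-bis(methoxymethoxy)-4-R*-2-[(1E)-3-methylbut-1-en-1-yl]benzene; 29 3-(methoxymethoxy)benzaldehyde
Product: 31 {2,6-bis(methoxymethoxy)-4-methoxy-3-R*-5-[(1E)-3-methylbut-1-en-1-yl]phenyl}[3-(methoxymethoxy)phenyl]methanol, via aryllithium 30 (not isolated)
Conditions: 27, n-BuLi, THF, 0 °C; then 29, −78 → 0 °C
Reagents that add atoms: none
Why: Directed ortho-metalation at the only ring C–H, which lies between two coordinating OMOM groups, followed by 1,2-addition of the aryllithium to the aldehyde; the new carbinol centre forms without control and is removed in step 15.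

Step 15
Reactants: 31 {2,6-bis(methoxymethoxy)-4-methoxy-3-R*-5-[(1E)-3-methylbut-1-en-1-yl]phenyl}[3-(methoxymethoxy)phenyl]methanol
Product: 32 {2,6-bis(methoxymethoxy)-4-methoxy-3-R*-5-[(1E)-3-methylbut-1-en-1-yl]phenyl}[3-(methoxymethoxy)phenyl]methanone
Conditions: Dess–Martin periodinane, NaHCO3, CH2Cl2, 0 °C → rt
Reagents that add atoms: none
Why: Dess–Martin oxidation of the diaryl carbinol under buffered, near-neutral conditions should give the benzophenone without touching the alkenes or the MOM ethers.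

Step 16
Reactants: 32 {2,6-bis(methoxymethoxy)-4-methoxy-3-R*-5-[(1E)-3-methylbut-1-en-1-yl]phenyl}[3-(methoxymethoxy)phenyl]methanone
Product: 33 {2,6-dihydroxy-4-methoxy-3-R*-5-[(1E)-3-methylbut-1-en-1-yl]phenyl}(3-hydroxyphenyl)methanone (CNP0208548.1)
Conditions: HCl (ca. 1 M), MeOH, 0 °C → rt
Reagents that add atoms: none
Why: Acid-catalysed transacetalisation to methanol removes the three MOM groups, the two beside the carbonyl being activated by hydrogen bonding to it, and dilute acid at or below room temperature should spare the alkenes and the stereocentre, which is not α to a carbonyl.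

**Compound list**
1 | (R)-(+)-limonene | CC1=CC[C@@H](CC1)C(=C)C | starting material
2 | (4R)-limonene 1,2-epoxide (both epoxide diastereomers) | CC12CC[C@H](CC1O2)C(=C)C | intermediate
3 | (4R)-1-methyl-4-(prop-1-en-2-yl)cyclohexane-1,2-diol (trans-diol) | CC1(O)CC[C@H](CC1O)C(=C)C | intermediate
4 | (3R)-6-oxo-3-(prop-1-en-2-yl)heptanal | CC(=O)CC[C@H](CC=O)C(=C)C | intermediate
5 | (3R)-6-oxo-3-(prop-1-en-2-yl)heptanoic acid | CC(=O)CC[C@H](CC(=O)O)C(=C)C | intermediate
6 | methyl (3R)-6-oxo-3-(prop-1-en-2-yl)heptanoate | CC(=O)CC[C@H](CC(=O)OC)C(=C)C | intermediate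
7 | methyl (3R)-6-methyl-3-(prop-1-en-2-yl)hept-6-enoate | C=C(C)CC[C@H](CC(=O)OC)C(=C)C | intermediate
8 | lithium enolate of (4R)-1,1-dibromo-7-methyl-4-(prop-1-en-2-yl)oct-7-en-2-one | C=C(C)CC[C@H](CC(O[Li])=C(Br)Br)C(=C)C | intermediate
9 | lithium (4R)-7-methyl-4-(prop-1-en-2-yl)oct-7-en-1-yn-1-olate | C=C(C)CC[C@H](CC#CO[Li])C(=C)C | intermediate
10 | triisopropyl{[(4R)-7-methyl-4-(prop-1-en-2-yl)oct-7-en-1-yn-1-yl]oxy}silane | C=C(C)CC[C@H](CC#CO[Si](C(C)C)(C(C)C)C(C)C)C(=C)C | intermediate
11 | acetone | CC(C)=O | starting material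
12 | ketene | C=C=O | intermediate
13 | 2-R*-3-[(triisopropylsilyl)oxy]cyclobut-2-en-1-one | C=C(C)CC[C@H](CC1=C(O[Si](C(C)C)(C(C)C)C(C)C)CC1=O)C(=C)C | intermediate
14 | 3-methylbut-1-yne | CC(C)C#C | starting material
15 | chlorobis(cyclopentadienyl)[(1E)-3-methylbut-1-en-1-yl]zirconium | CC(C)/C=C/[Zr+2]Cl.c1cc[cH-]c1.c1cc[cH-]c1 | intermediate
16 | (E)-1-iodo-3-methylbut-1-ene | CC(C)/C=C/I | intermediate
17 | 2-chloro-1,1-dimethoxyethane (chloroacetaldehyde dimethyl acetal) | COC(CCl)OC | starting material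
18 | lithium methoxyacetylide | COC#C[Li] | intermediate
19 | methoxyethynylzinc chloride | COC#C[Zn]Cl | intermediate
20 | (3E)-1-methoxy-5-methylhex-3-en-1-yne | COC#C/C=C/C(C)C | intermediate
21 | 2-R*-3-[(triisopropylsilyl)oxy]buta-1,3-dien-1-one (vinylketene) | C=C(C)CC[C@H](CC(=C=O)C(=C)O[Si](C(C)C)(C(C)C)C(C)C)C(=C)C | intermediate
22 | 3-methoxy-2-[(1E)-3-methylbut-1-en-1-yl]-4-R*-4-{1-[(triisopropylsilyl)oxy]ethenyl}cyclobut-2-en-1-one (both configurations at C4) | C=C(C)CC[C@H](CC1(C(=C)O[Si](C(C)C)(C(C)C)C(C)C)C(OC)=C(/C=C/C(C)C)C1=O)C(=C)C | intermediate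
23 | 3-methoxy-2-[(1E)-3-methylbut-1-en-1-yl]-4-R*-5-[(triisopropylsilyl)oxy]hexa-1,3,5-trien-1-one (dienylketene) | C=C(C)CC[C@H](CC(C(=C)O[Si](C(C)C)(C(C)C)C(C)C)=C(OC)C(=C=O)/C=C/C(C)C)C(=C)C | intermediate
24 | 3-methoxy-2-[(1E)-3-methylbut-1-en-1-yl]-4-R*-5-[(triisopropylsilyl)oxy]cyclohexa-2,4-dien-1-one | C=C(C)CC[C@H](CC1=C(O[Si](C(C)C)(C(C)C)C(C)C)CC(=O)C(/C=C/C(C)C)=C1OC)C(=C)C | intermediate
25 | 3-methoxy-4-R*-2-[(1E)-3-methylbut-1-en-1-yl]-5-[(triisopropylsilyl)oxy]phenol | C=C(C)CC[C@H](Cc1c(O[Si](C(C)C)(C(C)C)C(C)C)cc(O)c(/C=C/C(C)C)c1OC)C(=C)C | intermediate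
26 | 5-methoxy-4-R*-6-[(1E)-3-methylbut-1-en-1-yl]benzene-1,3-diol | C=C(C)CC[C@H](Cc1c(O)cc(O)c(/C=C/C(C)C)c1OC)C(=C)C | intermediate
27 | 3-methoxy-1,5-bis(methoxymethoxy)-4-R*-2-[(1E)-3-methylbut-1-en-1-yl]benzene | C=C(C)CC[C@H](Cc1c(OCOC)cc(OCOC)c(/C=C/C(C)C)c1OC)C(=C)C | intermediate
28 | 3-hydroxybenzaldehyde | O=Cc1cccc(O)c1 | starting material
29 | 3-(methoxymethoxy)benzaldehyde | O=Cc1cccc(OCOC)c1 | intermediate
30 | 2,6-bis(methoxymethoxy)-4-methoxy-3-R*-5-[(1E)-3-methylbut-1-en-1-yl]phenyllithium | C=C(C)CC[C@H](Cc1c(OCOC)c([Li])c(OCOC)c(/C=C/C(C)C)c1OC)C(=C)C | intermediate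
31 | {2,6-bis(methoxymethoxy)-4-methoxy-3-R*-5-[(1E)-3-methylbut-1-en-1-yl]phenyl}[3-(methoxymethoxy)phenyl]methanol (both carbinol epimers) | C=C(C)CC[C@H](Cc1c(OCOC)c(C(O)c2cccc(OCOC)c2)c(OCOC)c(/C=C/C(C)C)c1OC)C(=C)C | intermediate
32 | {2,6-bis(methoxymethoxy)-4-methoxy-3-R*-5-[(1E)-3-methylbut-1-en-1-yl]phenyl}[3-(methoxymethoxy)phenyl]methanone | C=C(C)CC[C@H](Cc1c(OCOC)c(C(=O)c2cccc(OCOC)c2)c(OCOC)c(/C=C/C(C)C)c1OC)C(=C)C | intermediate
33 | {2,6-dihydroxy-4-methoxy-3-[(2R)-5-methyl-2-(prop-1-en-2-yl)hex-5-en-1-yl]-5-[(1E)-3-methylbut-1-en-1-yl]phenyl}(3-hydroxyphenyl)methanone (CNP0208548.1) | C=C(C)CC[C@H](Cc1c(O)c(C(=O)c2cccc(O)c2)c(O)c(/C=C/C(C)C)c1OC)C(=C)C | target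

**Step count and risks**
Total step count: 16. Longest linear sequence: 13 steps (steps 1–7, 10–12 and 14–16).

Steps most likely to fail:

1. Step 10. The conjugated enynyl ether may oligomerise, or the vinylketene may be captured across the enyne or by the side-chain methallyl alkene, before the slow opening of the donor-stabilised cyclobutenone supplies enough vinylketene. The fallback builds the alkene after the ring; it sets out from cyclobutenone 13 and lithium methoxyacetylide 18 and comes back at bis-MOM ether 27. Acetylide 18 would be trapped with paraformaldehyde and the alkoxide silylated in the same flask (t-BuPh2SiCl, DMAP) to give tert-butyl[(3-methoxyprop-2-yn-1-yl)oxy]diphenylsilane F1, a non-conjugated methyl ynol ether that tolerates harder heating. Benzannulation of 13 with it (PhMe, 120–140 °C) should give 2-{[(tert-butyldiphenylsilyl)oxy]methyl}-3-methoxy-4-R*-5-[(triisopropylsilyl)oxy]phenol F2. Selective cleavage of the aryl silyl ether (n-Bu4NF, 1 equiv, −20 → 0 °C) would give 4-{[(tert-butyldiphenylsilyl)oxy]methyl}-5-methoxy-6-R*-benzene-1,3-diol F3, and MOMCl/i-Pr2NEt the bis-MOM ether F4. Removal of the alkyl silyl ether (n-Bu4NF, rt) would give [2-methoxy-4,6-bis(methoxymethoxy)-3-R*-phenyl]methanol F5, and MnO2 in CH2Cl2 the 2-methoxy-4,6-bis(methoxymethoxy)-3-R*-benzaldehyde F6. Julia–Kocienski olefination with the reagent 5-[(2-methylpropyl)sulfonyl]-1-phenyl-1H-tetrazole (CC(C)CS(=O)(=O)c1nnnn1-c1ccccc1; KN(SiMe3)2, DME, −60 °C → rt) should then install the E-alkene and deliver 27.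

2. Step 9. The volatile, acid-sensitive ynol ether may be lost by hydration or evaporation on isolation, and the cross-coupling may lag behind homocoupling of the zinc acetylide. The fallback replaces the coupling by an elimination; it sets out from iodide 16 and comes back at enynyl ether 20. Iodine–lithium exchange on 16 (t-BuLi, Et2O, −78 °C) and acylation with the Weinreb amide N,2-dimethoxy-N-methylacetamide would give (E)-1-methoxy-5-methylhex-3-en-2-one F7. Kinetic enolisation toward the methoxymethyl side and O-triflation (KN(SiMe3)2, PhNTf2, THF, −78 °C) would give (1Z,3E)-1-methoxy-5-methylhexa-1,3-dien-2-yl trifluoromethanesulfonate F8, and anti elimination of triflate with KOt-Bu (−78 → 0 °C) should give 20.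

3. Step 16. Before the third, non-chelated MOM ether is cleaved, the freed ortho phenol may add to the protonated isopropenyl group (chroman formation), or methanol may add to the 1,1-disubstituted alkenes. The fallback ends with fluoride instead of acid; it sets out from resorcinol 26 and aldehyde 28 and comes back at target 33. Resorcinol 26 would be protected with Me3SiCH2CH2OCH2Cl/i-Pr2NEt as 3-methoxy-4-R*-2-[(1E)-3-methylbut-1-en-1-yl]-1,5-bis{[2-(trimethylsilyl)ethoxy]methoxy}benzene F9, and 28 silylated (t-BuMe2SiCl, imidazole) to 3-[(tert-butyldimethylsilyl)oxy]benzaldehyde F10. Ortho-lithiation of F9 between the two acetal ethers (n-BuLi, THF, 0 °C) and addition to F10 would give the benzhydrol F11, and Dess–Martin oxidation the ketone F12. n-Bu4NF in THF/DMPU at 50–60 °C should then remove both acetal ethers and the silyl ether to give 33 without any acid.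

**Further compounds**
F1 | step 10 | tert-butyl[(3-methoxyprop-2-yn-1-yl)oxy]diphenylsilane | COC#CCO[Si](c1ccccc1)(c1ccccc1)C(C)(C)C
F2 | step 10 | 2-{[(tert-butyldiphenylsilyl)oxy]methyl}-3-methoxy-4-R*-5-[(triisopropylsilyl)oxy]phenol | C=C(C)CC[C@H](Cc1c(O[Si](C(C)C)(C(C)C)C(C)C)cc(O)c(CO[Si](c2ccccc2)(c2ccccc2)C(C)(C)C)c1OC)C(=C)C
F3 | step 10 | 4-{[(tert-butyldiphenylsilyl)oxy]methyl}-5-methoxy-6-R*-benzene-1,3-diol | C=C(C)CC[C@H](Cc1c(O)cc(O)c(CO[Si](c2ccccc2)(c2ccccc2)C(C)(C)C)c1OC)C(=C)C
F4 | step 10 | tert-butyl{[2-methoxy-4,6-bis(methoxymethoxy)-3-R*-phenyl]methoxy}diphenylsilane | C=C(C)CC[C@H](Cc1c(OCOC)cc(OCOC)c(CO[Si](c2ccccc2)(c2ccccc2)C(C)(C)C)c1OC)C(=C)C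
F5 | step 10 | [2-methoxy-4,6-bis(methoxymethoxy)-3-R*-phenyl]methanol | C=C(C)CC[C@H](Cc1c(OCOC)cc(OCOC)c(CO)c1OC)C(=C)C
F6 | step 10 | 2-methoxy-4,6-bis(methoxymethoxy)-3-R*-benzaldehyde | C=C(C)CC[C@H](Cc1c(OCOC)cc(OCOC)c(C=O)c1OC)C(=C)C
F7 | step 9 | (E)-1-methoxy-5-methylhex-3-en-2-one | COCC(=O)/C=C/C(C)C
F8 | step 9 | (1Z,3E)-1-methoxy-5-methylhexa-1,3-dien-2-yl trifluoromethanesulfonate | CO/C=C(\OS(=O)(=O)C(F)(F)F)/C=C/C(C)C
F9 | step 16 | 3-methoxy-4-R*-2-[(1E)-3-methylbut-1-en-1-yl]-1,5-bis{[2-(trimethylsilyl)ethoxy]methoxy}benzene | C=C(C)CC[C@H](Cc1c(OCOCC[Si](C)(C)C)cc(OCOCC[Si](C)(C)C)c(/C=C/C(C)C)c1OC)C(=C)C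
F10 | step 16 | 3-[(tert-butyldimethylsilyl)oxy]benzaldehyde | O=Cc1cccc(O[Si](C)(C)C(C)(C)C)c1
F11 | step 16 | {4-methoxy-3-R*-5-[(1E)-3-methylbut-1-en-1-yl]-2,6-bis{[2-(trimethylsilyl)ethoxy]methoxy}phenyl}{3-[(tert-butyldimethylsilyl)oxy]phenyl}methanol (both carbinol epimers) | C=C(C)CC[C@H](Cc1c(OCOCC[Si](C)(C)C)c(C(O)c2cccc(O[Si](C)(C)C(C)(C)C)c2)c(OCOCC[Si](C)(C)C)c(/C=C/C(C)C)c1OC)C(=C)C
F12 | step 16 | {4-methoxy-3-R*-5-[(1E)-3-methylbut-1-en-1-yl]-2,6-bis{[2-(trimethylsilyl)ethoxy]methoxy}phenyl}{3-[(tert-butyldimethylsilyl)oxy]phenyl}methanone | C=C(C)CC[C@H](Cc1c(OCOCC[Si](C)(C)C)c(C(=O)c2cccc(O[Si](C)(C)C(C)(C)C)c2)c(OCOCC[Si](C)(C)C)c(/C=C/C(C)C)c1OC)C(=C)C
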